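**Retrosynthetic overview**

- The strategy rests on the C8=C12 exocyclic methylene next to the C9 stereocentre (C9 carries C11 and ring C, C1'–C6'). C8–C9 is cut to a C9 radical (from a xanthate) and a C8≡C12 terminal alkyne, so ring B closes 6-exo-dig and the methylene is formed directly.
- The cyclisation precursor comes from C11–C1' bond formation (aryllithium opening of a C9/C11 epoxide on ring A). Ring A is elaborated from a cyclohexenone: asymmetric conjugate addition sets C5, anti formylation of the silyl enol ether sets quaternary C10, and Wolff–Kishner reduction removes the C1 oxygen.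
- Ring C is carried as a protected para-methoxyphenol and dearomatised only after ring B exists: quinone monoketal, face-selective epoxidation of C1'=C2', hydrolysis, directed reduction at C3'.
- Ring order: ring A and the arene ring C are bought, ring B is closed in the key step, the oxirane is the last ring.

Key step: step 14

Assumption: drimane numbering is used (C1–C10 decalin carbons, C11 the benzylic CH2, C12 the methylene carbon, C1'–C6' ring C with C1' on C11 and C6' the final ketone); the C9-oxygenated intermediates between the epoxide and the xanthate are carried as epimer mixtures because both epimers give the same C9 radical.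

**Route**

Step 1
Reactants: 1 5-hydroxy-2-methoxybenzaldehyde
Product: 2 2-methoxy-5-(methoxymethoxy)benzaldehyde
Conditions: MOMCl, iPr2NEt, CH2Cl2, 0 °C → rt
Reagents that add atoms: chloromethyl methyl ether, COCCl
Why: Williamson-type O-alkylation of the phenol with the chloromethyl ether masks the acidic OH as an acetal that later stabilises the ortho-aryllithium.

Step 2
Reactants: 2 2-methoxy-5-(methoxymethoxy)benzaldehyde
Product: 3 [2-methoxy-5-(methoxymethoxy)phenyl]methanol
Conditions: NaBH4, MeOH, 0 °C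
Reagents that add atoms: none
Why: Borohydride reduction of the aryl aldehyde gives the benzylic alcohol (the future C4' hydroxymethyl group) without touching the acetal.

Step 3
Reactants: 3 [2-methoxy-5-(methoxymethoxy)phenyl]methanol
Product: 4 tert-butyl{[2-methoxy-5-(methoxymethoxy)phenyl]methoxy}dimethylsilane
Conditions: TBSCl, imidazole, CH2Cl2, rt
Reagents that add atoms: tert-butyl(chloro)dimethylsilane, CC(C)(C)[Si](C)(C)Cl
Why: Standard silylation of a primary alcohol with a silyl chloride and imidazole gives a base-stable ether that should survive the organolithium, radical and oxidative steps.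

Step 4
Reactants: 4 tert-butyl{[2-methoxy-5-(methoxymethoxy)phenyl]methoxy}dimethylsilane
Product: 5 {[4-bromo-2-methoxy-5-(methoxymethoxy)phenyl]methoxy}(tert-butyl)dimethylsilane
Conditions: NBS, MeCN, 0 °C → rt
Reagents that add atoms: N-bromosuccinimide, O=C1CCC(=O)N1Br
Why: Electrophilic aromatic bromination of the hydroquinone diether should go para to the benzylic substituent and ortho to the methoxymethoxy group (C1'), the usual site in 2,5-dialkoxybenzyl systems, which fixes where C11 will be attached.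

Step 5
Reactants: 6 2,4,4-trimethylcyclohex-2-en-1-one; 7 but-3-en-1-ylmagnesium bromide
Product: 9 {[(3S)-3-(but-3-en-1-yl)-2,4,4-trimethylcyclohex-1-en-1-yl]oxy}trimethylsilane, via magnesium enolate 8 (not isolated)
Conditions: Cu(OTf)2 (3 mol %), chiral hydroxyalkyl-imidazolinium salt (carbene ligand precursor, 4 mol %, enantiomer chosen for the 3S product), Et2O, −30 °C; then Me3SiCl, Et3N, DMPU, −30 °C → rt
Reagents that add atoms: chlorotrimethylsilane, C[Si](C)(C)Cl
Why: Copper-catalysed asymmetric conjugate addition of a Grignard reagent to an α-methyl cyclic enone: the chiral carbene–copper complex selects the enone face and sets C5, and O-silylation of magnesium enolate 8 preserves the regiodefined tetrasubstituted enolate as its silyl ether.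

Step 6
Reactants: 9 {[(3S)-3-(but-3-en-1-yl)-2,4,4-trimethylcyclohex-1-en-1-yl]oxy}trimethylsilane
Product: 10 (2S,3S)-3-(but-3-en-1-yl)-2-(dimethoxymethyl)-2,4,4-trimethylcyclohexan-1-one
Conditions: HC(OMe)3, Me3SiOTf (10 mol %), CH2Cl2, −78 °C
Reagents that add atoms: trimethyl orthoformate, COC(OC)OC
Why: Mukaiyama-type alkylation of the silyl enol ether with the dimethoxycarbenium ion from the orthoformate forms the C10–C9 bond; attack anti to the pseudoaxial butenyl group on C5 should set the quaternary C10 with C9 trans to the C5 chain and the methyl group cis to it.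

Step 7
Reactants: 10 (2S,3S)-3-(but-3-en-1-yl)-2-(dimethoxymethyl)-2,4,4-trimethylcyclohexan-1-one
Product: 12 (1S,2S)-2-(but-3-en-1-yl)-1-(dimethoxymethyl)-1,3,3-trimethylcyclohexane, via hydrazone 11 (not isolated)
Conditions: N2H4·H2O, KOH, diethylene glycol, N2, 130 °C then 200 °C
Reagents that add atoms: none
Why: Wolff–Kishner reduction (Huang-Minlon procedure) removes the C1 carbonyl through hydrazone 11; the acetal and the isolated alkene should tolerate hot base under nitrogen, and the quaternary C10 cannot epimerise.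

Step 8
Reactants: 12 (1S,2S)-2-(but-3-en-1-yl)-1-(dimethoxymethyl)-1,3,3-trimethylcyclohexane
Product: 13 (1S,2S)-2-(but-3-en-1-yl)-1,3,3-trimethylcyclohexane-1-carbaldehyde
Conditions: 2 M aq HCl, THF, 40 °C
Reagents that add atoms: water, O
Why: Acid-catalysed acetal hydrolysis frees the C9 aldehyde, which has no α-hydrogen and therefore cannot epimerise or enolise.

Step 9
Reactants: 13 (1S,2S)-2-(but-3-en-1-yl)-1,3,3-trimethylcyclohexane-1-carbaldehyde
Product: 14 2-[(1S,2S)-2-(but-3-en-1-yl)-1,3,3-trimethylcyclohexyl]oxirane (C9 epimer mixture)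
Conditions: Me3S+ I−, KN(SiMe3)2, THF, 0 °C → rt
Reagents that add atoms: trimethylsulfonium iodide, C[S+](C)C.[I-]
Why: Corey–Chaykovsky epoxidation: the sulfonium ylide adds to the non-enolisable neopentyl aldehyde and the betaine closes to the terminal oxirane, C11 arriving as the ring CH2; the C9 configuration is left uncontrolled on purpose.

Step 10
Reactants: 5 {[4-bromo-2-methoxy-5-(methoxymethoxy)phenyl]methoxy}(tert-butyl)dimethylsilane; 14 2-[(1S,2S)-2-(but-3-en-1-yl)-1,3,3-trimethylcyclohexyl]oxirane (C9 epimer mixture)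
Product: 16 1-[(1S,2S)-2-(but-3-en-1-yl)-1,3,3-trimethylcyclohexyl]-2-[4-({[tert-butyl(dimethyl)silyl]oxy}methyl)-5-methoxy-2-(methoxymethoxy)phenyl]ethan-1-ol (C9 epimer mixture), via aryllithium 15 (not isolated)
Conditions: 5, n-BuLi, THF, −78 °C; then 14, BF3·OEt2, −78 °C
Reagents that add atoms: none
Why: Bromine–lithium exchange gives aryllithium 15, stabilised by the ortho methoxymethoxy group, and BF3-promoted SN2 opening of the terminal epoxide at its unhindered CH2 forms the C11–C1' bond and the C9 carbinol together.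

Step 11
Reactants: 16 1-[(1S,2S)-2-(but-3-en-1-yl)-1,3,3-trimethylcyclohexyl]-2-[4-({[tert-butyl(dimethyl)silyl]oxy}methyl)-5-methoxy-2-(methoxymethoxy)phenyl]ethan-1-ol (C9 epimer mixture)
Product: 17 3-[(1S,2S)-2-{2-[4-({[tert-butyl(dimethyl)silyl]oxy}methyl)-5-methoxy-2-(methoxymethoxy)phenyl]-1-hydroxyethyl}-2,6,6-trimethylcyclohexyl]propanal (C9 epimer mixture)
Conditions: OsO4 (2 mol %), NaIO4, 2,6-lutidine, dioxane–H2O, rt
Reagents that add atoms: osmium tetroxide, O=[Os](=O)(=O)=O; sodium periodate, [Na+].[O-]I(=O)(=O)=O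
Why: Lemieux–Johnson oxidation (catalytic osmylation then periodate cleavage) cuts only the terminal alkene to the C8 aldehyde, the buffered neutral medium leaving the electron-rich arene, the acetal and the silyl ether alone.

Step 12
Reactants: 17 3-[(1S,2S)-2-{2-[4-({[tert-butyl(dimethyl)silyl]oxy}methyl)-5-methoxy-2-(methoxymethoxy)phenyl]-1-hydroxyethyl}-2,6,6-trimethylcyclohexyl]propanal (C9 epimer mixture)
Product: 18 1-[(1S,2S)-2-(but-3-yn-1-yl)-1,3,3-trimethylcyclohexyl]-2-[4-({[tert-butyl(dimethyl)silyl]oxy}methyl)-5-methoxy-2-(methoxymethoxy)phenyl]ethan-1-ol (C9 epimer mixture)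
Conditions: dimethyl (1-diazo-2-oxopropyl)phosphonate, K2CO3, MeOH, 0 °C → rt
Reagents that add atoms: dimethyl (1-diazo-2-oxopropyl)phosphonate, CC(=O)C(=[N+]=[N-])P(=O)(OC)OC
Why: The Ohira–Bestmann modification of the Seyferth–Gilbert homologation converts the C8 aldehyde into the C8≡C12 terminal alkyne (C12 from the reagent) under mild carbonate conditions compatible with the free carbinol.

Step 13
Reactants: 18 1-[(1S,2S)-2-(but-3-yn-1-yl)-1,3,3-trimethylcyclohexyl]-2-[4-({[tert-butyl(dimethyl)silyl]oxy}methyl)-5-methoxy-2-(methoxymethoxy)phenyl]ethan-1-ol (C9 epimer mixture)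
Product: 20 O-{1-[(1S,2S)-2-(but-3-yn-1-yl)-1,3,3-trimethylcyclohexyl]-2-[4-({[tert-butyl(dimethyl)silyl]oxy}methyl)-5-methoxy-2-(methoxymethoxy)phenyl]ethyl} S-methyl carbonodithioate (C9 epimer mixture), via sodium xanthate salt 19 (not isolated)
Conditions: NaH, THF, 0 °C; CS2; MeI, 0 °C → rt
Reagents that add atoms: carbon disulfide, S=C=S; iodomethane, CI
Why: Xanthate formation as in the Barton–McCombie sequence: the alkoxide, formed selectively because the carbinol is far more acidic than the alkyne C–H, adds to CS2 and the dithiocarbonate salt 19 is S-methylated.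

Step 14
Reactants: 20 O-{1-[(1S,2S)-2-(but-3-yn-1-yl)-1,3,3-trimethylcyclohexyl]-2-[4-({[tert-butyl(dimethyl)silyl]oxy}methyl)-5-methoxy-2-(methoxymethoxy)phenyl]ethyl} S-methyl carbonodithioate (C9 epimer mixture)
Product: 21 tert-butyl{[2-methoxy-5-(methoxymethoxy)-4-{[(1S,4aS,8aS)-5,5,8a-trimethyl-2-methylidenedecahydronaphthalen-1-yl]methyl}phenyl]methoxy}dimethylsilane
Conditions: Bu3SnH, AIBN (both by syringe pump), PhMe (high dilution), 100 °C
Reagents that add atoms: none
Why: Bu3Sn• adds to the thiocarbonyl sulfur and the C9–O bond breaks, so both xanthate epimers give the same planar secondary C9 radical, which adds to C8 of the terminal alkyne; the C12 vinyl radical then takes hydrogen from Bu3SnH and carries the chain. The closest known reaction type is the tin hydride-mediated cyclisation of xanthate-derived (Barton–McCombie) alkyl radicals onto alkynes to give methylenecycloalkanes. Ring B closes in the 6-exo-dig mode by forming C8–C9. C9 is set in a chair-like transition state built on the trans-diequatorial C5 and C10 chains of ring A, in which the arylmethyl group (C11) lies pseudoequatorial and the C9 hydrogen pseudoaxial on the α face, anti to the axial C10 methyl group, which should give the trans-decalin with 9α-H. The step needs ring closure to outrun hydrogen transfer to the C9 radical and the 1,5-hydrogen shift from C7, and it needs exo rather than endo attack: slow addition of the hydride at high dilution and the hold of ring A on the two chains secure the first, and the terminal alkyne, whose unsubstituted C12 would have to form a seven-membered ring, secures the second. The alkyne gives the C8=C12 methylene at once, with no alkene-position problem and no acid.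

Step 15
Reactants: 21 tert-butyl{[2-methoxy-5-(methoxymethoxy)-4-{[(1S,4aS,8aS)-5,5,8a-trimethyl-2-methylidenedecahydronaphthalen-1-yl]methyl}phenyl]methoxy}dimethylsilane
Product: 23 5-({[tert-butyl(dimethyl)silyl]oxy}methyl)-4-methoxy-2-{[(1S,4aS,8aS)-5,5,8a-trimethyl-2-methylidenedecahydronaphthalen-1-yl]methyl}phenol, via aryl trimethylsilyl ether 22 (not isolated)
Conditions: Me3SiOTf, 2,2'-bipyridyl, CH2Cl2, 0 °C → rt; then H2O
Reagents that add atoms: none
Why: Silyl triflate–bipyridyl cleavage of an aromatic methoxymethyl ether: the buffered aprotic conditions convert the aryl acetal into silyl ether 22, which water hydrolyses to the phenol, while the primary silyl ether and the acid-sensitive exocyclic alkene should be untouched.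

Step 16
Reactants: 23 5-({[tert-butyl(dimethyl)silyl]oxy}methyl)-4-methoxy-2-{[(1S,4aS,8aS)-5,5,8a-trimethyl-2-methylidenedecahydronaphthalen-1-yl]methyl}phenol
Product: 24 5-({[tert-butyl(dimethyl)silyl]oxy}methyl)-4,4-dimethoxy-2-{[(1S,4aS,8aS)-5,5,8a-trimethyl-2-methylidenedecahydronaphthalen-1-yl]methyl}cyclohexa-2,5-dien-1-one
Conditions: PhI(OAc)2, MeOH, 0 °C
Reagents that add atoms: methanol, CO
Why: Oxidative dearomatisation of a para-methoxyphenol with a hypervalent iodine reagent in methanol: the phenoxenium ion is trapped by methanol at C3', giving the quinone monoketal with the free carbonyl at C6'.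

Step 17
Reactants: 24 5-({[tert-butyl(dimethyl)silyl]oxy}methyl)-4,4-dimethoxy-2-{[(1S,4aS,8aS)-5,5,8a-trimethyl-2-methylidenedecahydronaphthalen-1-yl]methyl}cyclohexa-2,5-dien-1-one
Product: 25 (1S,6R)-4-({[tert-butyl(dimethyl)silyl]oxy}methyl)-5,5-dimethoxy-1-{[(1S,4aS,8aS)-5,5,8a-trimethyl-2-methylidenedecahydronaphthalen-1-yl]methyl}-7-oxabicyclo[4.1.0]hept-3-en-2-one
Conditions: t-BuOOH, aq NaOH, N-benzylcinchonidinium chloride (10 mol %), PhMe, 0 °C → rt
Reagents that add atoms: tert-butyl hydroperoxide, CC(C)(C)OO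
Why: Asymmetric Weitz–Scheffer epoxidation under chiral phase-transfer catalysis: the peroxide anion adds to C2', the only unsubstituted β-carbon, so C1'=C2' reacts and C4'=C5' does not, and the chiral ammonium ion pair chooses the face, setting C1' and C2' together as the cis-fused oxirane.

Step 18
Reactants: 25 (1S,6R)-4-({[tert-butyl(dimethyl)silyl]oxy}methyl)-5,5-dimethoxy-1-{[(1S,4aS,8aS)-5,5,8a-trimethyl-2-methylidenedecahydronaphthalen-1-yl]methyl}-7-oxabicyclo[4.1.0]hept-3-en-2-one
Product: 26 (1S,6R)-4-(hydroxymethyl)-1-{[(1S,4aS,8aS)-5,5,8a-trimethyl-2-methylidenedecahydronaphthalen-1-yl]methyl}-7-oxabicyclo[4.1.0]hept-3-ene-2,5-dione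
Conditions: 48% aq HF, MeCN, 0 °C
Reagents that add atoms: water, O
Why: Aqueous HF hydrolyses the dimethyl ketal to the C3' ketone and cleaves the silyl ether in the same operation; the epoxide, flanked by two carbonyl groups, should resist acid opening.

Step 19
Reactants: 26 (1S,6R)-4-(hydroxymethyl)-1-{[(1S,4aS,8aS)-5,5,8a-trimethyl-2-methylidenedecahydronaphthalen-1-yl]methyl}-7-oxabicyclo[4.1.0]hept-3-ene-2,5-dione
Product: 27 (1S,5S,6S)-5-hydroxy-4-(hydroxymethyl)-1-{[(1S,4aS,8aS)-5,5,8a-trimethyl-2-methylidenedecahydronaphthalen-1-yl]methyl}-7-oxabicyclo[4.1.0]hept-3-en-2-one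
Conditions: NaBH(OAc)3, AcOH, MeCN, −20 → 0 °C
Reagents that add atoms: none
Why: Hydroxyl-directed triacetoxyborohydride reduction (Saksena–Evans reduction): the C4' hydroxymethyl group binds boron and delivers hydride to the neighbouring C3' carbonyl and not to the remote, hindered C6' carbonyl, on the face anti to the epoxide C–O bond, so the new C3' hydroxyl should be cis to the epoxide oxygen as in the target.

**Compound list**

1 | 5-hydroxy-2-methoxybenzaldehyde | COc1ccc(O)cc1C=O | starting material
2 | 2-methoxy-5-(methoxymethoxy)benzaldehyde | COCOc1ccc(OC)c(C=O)c1 | intermediate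
3 | [2-methoxy-5-(methoxymethoxy)phenyl]methanol | COCOc1ccc(OC)c(CO)c1 | intermediate
4 | tert-butyl{[2-methoxy-5-(methoxymethoxy)phenyl]methoxy}dimethylsilane | COCOc1ccc(OC)c(CO[Si](C)(C)C(C)(C)C)c1 | intermediate
5 | {[4-bromo-2-methoxy-5-(methoxymethoxy)phenyl]methoxy}(tert-butyl)dimethylsilane | COCOc1cc(CO[Si](C)(C)C(C)(C)C)c(OC)cc1Br | intermediate
6 | 2,4,4-trimethylcyclohex-2-en-1-one | CC1=CC(C)(C)CCC1=O | starting material
7 | but-3-en-1-ylmagnesium bromide | C=CCC[Mg]Br | starting material
8 | bromomagnesium (3S)-3-(but-3-en-1-yl)-2,4,4-trimethylcyclohex-1-en-1-olate (magnesium enolate) | C=CCC[C@H]1C(C)(C)CCC(O[Mg]Br)=C1C | intermediate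
9 | {[(3S)-3-(but-3-en-1-yl)-2,4,4-trimethylcyclohex-1-en-1-yl]oxy}trimethylsilane | C=CCC[C@H]1C(C)(C)CCC(O[Si](C)(C)C)=C1C | intermediate
10 | (2S,3S)-3-(but-3-en-1-yl)-2-(dimethoxymethyl)-2,4,4-trimethylcyclohexan-1-one | C=CCC[C@H]1C(C)(C)CCC(=O)[C@]1(C)C(OC)OC | intermediate
11 | hydrazone of ketone 10 (C=N–NH2 at C1; stereocentres unchanged) | C=CCC[C@H]1C(C)(C)CCC(=NN)[C@]1(C)C(OC)OC | intermediate
12 | (1S,2S)-2-(but-3-en-1-yl)-1-(dimethoxymethyl)-1,3,3-trimethylcyclohexane | C=CCC[C@H]1C(C)(C)CCC[C@]1(C)C(OC)OC | intermediate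
13 | (1S,2S)-2-(but-3-en-1-yl)-1,3,3-trimethylcyclohexane-1-carbaldehyde | C=CCC[C@H]1C(C)(C)CCC[C@]1(C)C=O | intermediate
14 | 2-[(1S,2S)-2-(but-3-en-1-yl)-1,3,3-trimethylcyclohexyl]oxirane (C9 epimer mixture) | C=CCC[C@H]1C(C)(C)CCC[C@]1(C)C1CO1 | intermediate
15 | {4-({[tert-butyl(dimethyl)silyl]oxy}methyl)-5-methoxy-2-(methoxymethoxy)phenyl}lithium (aryllithium) | [Li]c1cc(OC)c(CO[Si](C)(C)C(C)(C)C)cc1OCOC | intermediate
16 | 1-[(1S,2S)-2-(but-3-en-1-yl)-1,3,3-trimethylcyclohexyl]-2-[4-({[tert-butyl(dimethyl)silyl]oxy}methyl)-5-methoxy-2-(methoxymethoxy)phenyl]ethan-1-ol (C9 epimer mixture) | C=CCC[C@H]1C(C)(C)CCC[C@]1(C)C(O)Cc1cc(OC)c(CO[Si](C)(C)C(C)(C)C)cc1OCOC | intermediate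
17 | 3-[(1S,2S)-2-{2-[4-({[tert-butyl(dimethyl)silyl]oxy}methyl)-5-methoxy-2-(methoxymethoxy)phenyl]-1-hydroxyethyl}-2,6,6-trimethylcyclohexyl]propanal (C9 epimer mixture) | O=CCC[C@H]1C(C)(C)CCC[C@]1(C)C(O)Cc1cc(OC)c(CO[Si](C)(C)C(C)(C)C)cc1OCOC | intermediate
18 | 1-[(1S,2S)-2-(but-3-yn-1-yl)-1,3,3-trimethylcyclohexyl]-2-[4-({[tert-butyl(dimethyl)silyl]oxy}methyl)-5-methoxy-2-(methoxymethoxy)phenyl]ethan-1-ol (C9 epimer mixture) | C#CCC[C@H]1C(C)(C)CCC[C@]1(C)C(O)Cc1cc(OC)c(CO[Si](C)(C)C(C)(C)C)cc1OCOC | intermediate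
19 | sodium O-alkyl carbonodithioate of alcohol 18 (sodium xanthate salt) | C#CCC[C@H]1C(C)(C)CCC[C@]1(C)C(OC(=S)[S-])Cc1cc(OC)c(CO[Si](C)(C)C(C)(C)C)cc1OCOC.[Na+] | intermediate
20 | O-{1-[(1S,2S)-2-(but-3-yn-1-yl)-1,3,3-trimethylcyclohexyl]-2-[4-({[tert-butyl(dimethyl)silyl]oxy}methyl)-5-methoxy-2-(methoxymethoxy)phenyl]ethyl} S-methyl carbonodithioate (C9 epimer mixture) | C#CCC[C@H]1C(C)(C)CCC[C@]1(C)C(OC(=S)SC)Cc1cc(OC)c(CO[Si](C)(C)C(C)(C)C)cc1OCOC | intermediate
21 | tert-butyl{[2-methoxy-5-(methoxymethoxy)-4-{[(1S,4aS,8aS)-5,5,8a-trimethyl-2-methylidenedecahydronaphthalen-1-yl]methyl}phenyl]methoxy}dimethylsilane | C=C1CC[C@H]2C(C)(C)CCC[C@]2(C)[C@H]1Cc1cc(OC)c(CO[Si](C)(C)C(C)(C)C)cc1OCOC | intermediate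
22 | trimethylsilyl ether of phenol 23 (aryl trimethylsilyl ether) | C=C1CC[C@H]2C(C)(C)CCC[C@]2(C)[C@H]1Cc1cc(OC)c(CO[Si](C)(C)C(C)(C)C)cc1O[Si](C)(C)C | intermediate
23 | 5-({[tert-butyl(dimethyl)silyl]oxy}methyl)-4-methoxy-2-{[(1S,4aS,8aS)-5,5,8a-trimethyl-2-methylidenedecahydronaphthalen-1-yl]methyl}phenol | C=C1CC[C@H]2C(C)(C)CCC[C@]2(C)[C@H]1Cc1cc(OC)c(CO[Si](C)(C)C(C)(C)C)cc1O | intermediate
24 | 5-({[tert-butyl(dimethyl)silyl]oxy}methyl)-4,4-dimethoxy-2-{[(1S,4aS,8aS)-5,5,8a-trimethyl-2-methylidenedecahydronaphthalen-1-yl]methyl}cyclohexa-2,5-dien-1-one | C=C1CC[C@H]2C(C)(C)CCC[C@]2(C)[C@H]1CC1=CC(OC)(OC)C(CO[Si](C)(C)C(C)(C)C)=CC1=O | intermediate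
25 | (1S,6R)-4-({[tert-butyl(dimethyl)silyl]oxy}methyl)-5,5-dimethoxy-1-{[(1S,4aS,8aS)-5,5,8a-trimethyl-2-methylidenedecahydronaphthalen-1-yl]methyl}-7-oxabicyclo[4.1.0]hept-3-en-2-one | C=C1CC[C@H]2C(C)(C)CCC[C@]2(C)[C@H]1C[C@]12O[C@H]1C(OC)(OC)C(CO[Si](C)(C)C(C)(C)C)=CC2=O | intermediate
26 | (1S,6R)-4-(hydroxymethyl)-1-{[(1S,4aS,8aS)-5,5,8a-trimethyl-2-methylidenedecahydronaphthalen-1-yl]methyl}-7-oxabicyclo[4.1.0]hept-3-ene-2,5-dione | C=C1CC[C@H]2C(C)(C)CCC[C@]2(C)[C@H]1C[C@]12O[C@H]1C(=O)C(CO)=CC2=O | intermediate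
27 | (1S,5S,6S)-5-hydroxy-4-(hydroxymethyl)-1-{[(1S,4aS,8aS)-5,5,8a-trimethyl-2-methylidenedecahydronaphthalen-1-yl]methyl}-7-oxabicyclo[4.1.0]hept-3-en-2-one (CNP0174686.2) | C=C1CC[C@H]2C(C)(C)CCC[C@]2(C)[C@H]1C[C@]12O[C@H]1[C@@H](O)C(CO)=CC2=O | target

**Step count and risks**

Total step count: 19. Longest linear sequence: 15 steps (steps 5 to 19, from enone 6); the arene branch (steps 1 to 4) joins at step 10.

Risk 1 (step 14, key step). What may go wrong: hydrogen transfer from Bu3SnH to the C9 radical, or a 1,5-hydrogen shift from the propargylic C7, before the slow 6-exo-dig closure; attack of the C12 vinyl radical on ring C; incomplete facial control at C9. Fallback: reverse the roles of radical and acceptor. It sets out from xanthate 20. Chugaev syn-elimination (o-dichlorobenzene, 180 °C) toward the only β-hydrogens, those on C11, would give the (E)-styrene enyne F1. Bu3SnH/AIBN would then add a stannyl radical to C12; the C8 vinyl radical closes 6-exo-trig onto C9 of the styrene, a fast and polarity-matched addition that leaves a benzylic C11 radical, which the hydride reduces, giving vinylstannane F2. Protodestannylation on acidic silica gel comes back to the route at 21.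

Risk 2 (step 5). What may go wrong: slow or poorly face-selective copper-catalysed addition at a β-carbon flanked by the gem-dimethyl group and the α-methyl group, with uncatalysed 1,2-addition of the Grignard reagent competing. Fallback: set C5 on the unmethylated enone and bring in the C10 methyl group afterwards. It sets out from Grignard reagent 7 and uses commercial 4,4-dimethylcyclohex-2-en-1-one F3 in place of 6. Transmetallation of 7 with ZnCl2 (dioxane to remove magnesium salts) would give bis(but-3-en-1-yl)zinc F4, which adds to F3 under Cu(OTf)2/chiral phosphoramidite catalysis, a substrate on which this catalyst system is well established. The zinc enolate is trapped with formaldehyde to give hydroxymethyl ketone F5, which is dehydrated (MsCl, Et3N, then DBU) to α-methylene ketone F6. Conjugate hydride addition (LiBH(s-Bu)3, THF, −78 °C) and O-silylation (Me3SiCl, Et3N) regenerate the same tetrasubstituted enolate and come back to the route at 9.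

Risk 3 (step 17). What may go wrong: poor facial selectivity, because the remote drimane unit gives no bias and control by the ion pair may be incomplete. Fallback: auxiliary control through a chiral ketal. It sets out from monoketal 24. Transketalisation with (2S,4S)-pentane-2,4-diol (PPTS, benzene, 4 Å sieves) would give the C2-symmetric spiroketal F7, whose axial methyl group shields one face of the neighbouring C2'. Weitz–Scheffer epoxidation (t-BuOOH, DBU, CH2Cl2) then gives F8; the antipodal diol is used if the sense turns out to be the wrong one. Aqueous HF in MeCN removes the auxiliary ketal and the silyl group and comes back to the route at 26.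

**Further compounds**

F1 | step 14 | (E)-styrene enyne from 20 (C9=C11 alkene in place of the xanthate; ring A stereocentres as in 20) | C#CCC[C@H]1C(C)(C)CCC[C@]1(C)/C=C/c1cc(OC)c(CO[Si](C)(C)C(C)(C)C)cc1OCOC
F2 | step 14 | vinylstannane (compound 21 carrying a tributylstannyl group on C12) | CCCC[Sn](CCCC)(CCCC)C=C1CC[C@H]2C(C)(C)CCC[C@]2(C)[C@H]1Cc1cc(OC)c(CO[Si](C)(C)C(C)(C)C)cc1OCOC
F3 | step 5 | 4,4-dimethylcyclohex-2-en-1-one (commercial; used in place of 6) | CC1(C)CCC(=O)C=C1
F4 | step 5 | bis(but-3-en-1-yl)zinc | C=CCC[Zn]CCC=C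
F5 | step 5 | 3-(but-3-en-1-yl)-2-(hydroxymethyl)-4,4-dimethylcyclohexan-1-one (C5 as in 9; C10 epimerisable) | C=CCC[C@H]1C(C)(C)CCC(=O)C1CO
F6 | step 5 | 3-(but-3-en-1-yl)-4,4-dimethyl-2-methylidenecyclohexan-1-one (C5 as in 9) | C=CCC[C@H]1C(C)(C)CCC(=O)C1=C
F7 | step 17 | (2S,4S)-pentane-2,4-diyl spiroketal analogue of 24 | C=C1CC[C@H]2C(C)(C)CCC[C@]2(C)[C@H]1CC1=CC2(O[C@@H](C)C[C@H](C)O2)C(CO[Si](C)(C)C(C)(C)C)=CC1=O
F8 | step 17 | (2S,4S)-pentane-2,4-diyl spiroketal analogue of 25 (C1'–C2' epoxide) | C=C1CC[C@H]2C(C)(C)CCC[C@]2(C)[C@H]1C[C@]12O[C@H]1C1(O[C@@H](C)C[C@H](C)O1)C(CO[Si](C)(C)C(C)(C)C)=CC2=O
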